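Oak's feed brings in 0.0333 mM min⁻¹ of substrate, while the eta run loses 0.400 mM min⁻¹ between 25.0 min and 50.0 min, so we must ask how substrate divides when the tank holds little of it.

all flasks: free catalyst 64 µM
- beta: substrate 20 mM; reagent 36 mM; run made earlier
- eta: substrate 28 mM; reagent 36 mM; run made earlier
- epsilon: substrate 44 mM; reagent 36 mM; run made earlier
- oak: substrate 20 mM; reagent 36.0 mM; a single well-mixed tank run continuously and read at steady state, 10.0 h in it on average
- larch: substrate 20 mM; reagent 36.0 mM; a closed flask charged with all of it at once and left for 1.0 h; time 1.0 h
- maple: substrate 20 mM; reagent 36.0 mM; a single well-mixed tank run continuously and read at steady state, 1.0 h in it on average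
- alder: substrate 20 mM; reagent 36.0 mM (fed, over 0.800 h); all but reagent at the start; reagent goes in evenly over 0.800 h, the run ends at 1.0 h; time 1.0 h

| run | time / min | target / % | side product / % | substrate / % |
|---|---|---|---|---|
| beta | 5.00 | 3.2 | 7.7 | 87.7 |
| beta | 8.00 | 3.1 | 14.6 | 83.0 |
| beta | 12.0 | 3.0 | 23.0 | 72.8 |
| beta | 20.0 | 6.6 | 42.2 | 52.1 |
| beta | 40.0 | 6.5 | 74.1 | 17.4 |
| beta | 60.0 | 11.8 | 85.6 | 1.6 |
| eta | 12.0 | 2.7 | 19.1 | 79.6 |
| eta | 25.0 | 2.9 | 40.7 | 57.2 |
| eta | 40.0 | 4.8 | 62.7 | 34.3 |
| eta | 50.0 | 5.7 | 74.1 | 21.5 |
| eta | 60.0 | 5.9 | 84.6 | 11.9 |
| eta | 80.0 | 6.9 | 91.3 | 1.0 |
| epsilon | 12.0 | 0 | 14.4 | 84.7 |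
| epsilon | 25.0 | 1.0 | 28.7 | 69.6 |
| epsilon | 40.0 | 0 | 42.4 | 56.0 |
| epsilon | 50.0 | 2.8 | 52.1 | 47.4 |
| epsilon | 60.0 | 0 | 59.9 | 38.1 |
| epsilon | 80.0 | 0.8 | 75.0 | 22.8 |

(scatter of a reading: 1 percentage point)

- percentages count the substrate that a species holds: one side product counts as two
- the stated concentrations are those of everything mixed, before any reaction; amounts are the same in each set-up
- the feed brings no volume worth counting
- the earlier runs were made in a closed, stirred flask

- the set-up with the highest share of target in all that became target or side product, at the outlet or at the end ("none" if the first two lie within 2 percentage points) (oak / larch / maple / alder / none)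
- share of target in all that became target or side product, at the outlet or at the end, oak
- share of target in all that became target or side product, at the outlet or at the end, larch
- share of target in all that became target or side product, at the outlet or at the end, maple
- share of target in all that became target or side product, at the outlet or at the end, alder

Side product climbs while target stays small, and side product holds two substrate, so we read it as target plus substrate. In the eta run at 40.0 min, 1.34 mM of target stands beside 9.60 mM of substrate. But target isn't level: it rises 0.0314 mM min⁻¹, so the catalyst route and the target route each take about half of the loss, and the mean of target times substrate over the three eta readings in that window gives the target route's constant.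

Loss at high substrate barely follows the charge, so the catalyst route isn't first order there. At the end of the beta and eta runs, however, substrate falls away at 0.122 min⁻¹, and we take that as the catalyst route at low substrate. The objections pull opposite ways: that figure includes the target route, yet its window starts above the first-order range. The last readings also sit near the scatter of 1 percentage point, so what follows is rough.

Dividing the catalyst constant by the target constant gives the crossover target, the target level at which both routes take substrate equally (a selectivity factor with the unit of a concentration): 7.20 mM.

In oak, the level of substrate cancels from the split, as we take both routes first order in it. Side product over all turnovers equals target over crossover, while target plus side product counted as two makes up the charge. That gives 4.54 mM of target, a share of 22.7%. For larch we take the last beta reading, 12.1%, and we put maple and alder near it.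

The forecast names oak at 50%, “the best by far but uncertain”, with larch 11%, maple 9% and alder 4.5%, so it differs from our oak.

The best set-up is oak: oak 22.5%, larch 12.4%, maple 11.3%, alder 9.04%.

    reagent + free catalyst → catalyst intermediate A (k = 2.70 M⁻¹ s⁻¹)
    substrate + catalyst intermediate A → catalyst intermediate B (k = 44.0 M⁻¹ s⁻¹)
    catalyst intermediate B ⇌ catalyst intermediate C (K = 3.00, k = 0.350 s⁻¹)
    catalyst intermediate C → free catalyst + target (k = 30.0 s⁻¹)
    substrate + target → side product (k = 0.360 M⁻¹ s⁻¹)

Oak's 22.5% stands beside our 22.7%. In larch at 1.00 h, substrate's half-life through catalyst intermediate A is 0.083 h, shorter than the 0.219 h through target. With the crossover 7.20 mM and 2.45 mM of target, each remaining substrate nets 0.493 of a target, so the 1.31% left lifts target from 12.2% to 12.9%, and larch at 10.0 h holds 12.9%.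

The readings come from a simulation for substances that don't exist, and the scatter is random.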